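**Retrosynthetic overview**
- The N‑methyl group comes last, by hydride reduction of an N1‑Boc carbamate on the finished tetracycle.
- The furan ring comes from an ortho‑iodophenol and 2‑methylbut‑3‑yn‑2‑ol by Sonogashira coupling/5‑endo‑dig annulation (C–I reacts, C–Br stays).
- The indoline and pyrrolidine rings, with C3a and C8a, come from one chiral‑phosphoric‑acid‑catalysed interrupted Fischer indolization of a 2‑bromo‑5‑hydroxy‑4‑iodophenylhydrazine with a racemic 3‑prenyl N‑Boc‑pyrrolidin‑2‑ol; Br blocks the second ortho position.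
- The hydrazine comes from 3‑amino‑4‑bromophenol (iodination, diazotization/reduction); the hemiaminal from N‑Boc‑pyrrolidin‑2‑one (prenylation, partial reduction).
- Ring order: benzene (purchased) → indoline and pyrrolidine together → furan.

Assumption: the sense of induction of the chiral phosphoric acid in step 5 must be established in a first run; the route is written with the enantiomer of STRIP (the SPINOL phosphoric acid with 2,4,6‑triisopropylphenyl groups) that gives the (3aS,8aS) series.

**Step 1**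
Reactants: 1 3‑amino‑4‑bromophenol
Product: 2 5‑amino‑4‑bromo‑2‑iodophenol
Conditions: NIS (1.0 equiv), MeCN, −10 → 0 °C, dark
Reagents that add atoms: N‑iodosuccinimide, O=C1CCC(=O)N1I
Why: Electrophilic aromatic iodination goes para to NH2 and ortho to OH, the only unhindered activated C–H (the site between OH and NH2 is flanked on both sides and the site para to OH carries Br).

**Step 2**
Reactants: 2 5‑amino‑4‑bromo‑2‑iodophenol
Product: 4 4‑bromo‑5‑hydrazinyl‑2‑iodophenol, via diazonium chloride 3 (not isolated)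
Conditions: NaNO2, 6 M HCl, −5 °C; then SnCl2·2H2O, conc. HCl, 0 °C; NaHCO3 work‑up under Ar, used at once
Reagents that add atoms: sodium nitrite, [Na+].[O-]N=O
Why: Diazotization followed by Sn(II) reduction of the diazonium salt is the classical arylhydrazine synthesis; the strongly acidic medium suppresses azo coupling onto the phenol and aryl I/Br are inert to SnCl2.

**Step 3**
Reactants: 5 tert‑butyl 2‑oxopyrrolidine‑1‑carboxylate; 6 1‑bromo‑3‑methylbut‑2‑ene (prenyl bromide)
Product: 7 tert‑butyl 3‑(3‑methylbut‑2‑en‑1‑yl)‑2‑oxopyrrolidine‑1‑carboxylate (racemic)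
Conditions: LiHMDS (1.05 equiv), THF, −78 °C; then 6, −78 → −30 °C
Reagents that add atoms: none
Why: Enolate alkylation of the Boc‑activated lactam, with SN2 attack at the primary allylic carbon giving the linear prenyl group; the racemic stereocentre is erased in step 5.

**Step 4**
Reactants: 7 tert‑butyl 3‑(3‑methylbut‑2‑en‑1‑yl)‑2‑oxopyrrolidine‑1‑carboxylate
Product: 8 tert‑butyl 2‑hydroxy‑3‑(3‑methylbut‑2‑en‑1‑yl)pyrrolidine‑1‑carboxylate (racemic, cis/trans mixture)
Conditions: LiBHEt3 (1.2 equiv), THF, −78 °C; H2O quench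
Reagents that add atoms: none
Why: Partial reduction of an N‑acyl lactam with Super‑Hydride stops at the stable tetrahedral alkoxide and delivers the N‑Boc hemiaminal, a masked 4‑(Boc‑amino)aldehyde; its stereocentres are irrelevant.

**Step 5**
Reactants: 4 4‑bromo‑5‑hydrazinyl‑2‑iodophenol; 8 tert‑butyl 2‑hydroxy‑3‑(3‑methylbut‑2‑en‑1‑yl)pyrrolidine‑1‑carboxylate
Product: 11 tert‑butyl (3aS,8aS)‑7‑bromo‑4‑hydroxy‑5‑iodo‑3a‑(3‑methylbut‑2‑en‑1‑yl)‑3,3a,8,8a‑tetrahydropyrrolo[2,3‑b]indole‑1(2H)‑carboxylate, via hydrazone 9 (not isolated), via 3H‑indole 10 (not isolated)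
Conditions: 4 Å MS, PhMe, rt, 2 h; then STRIP (10 mol%; enantiomer chosen for the drawn configuration), Amberlite CG50, 45 °C, 48–72 h
Reagents that add atoms: none
Why: Proposed new method: an enantioselective interrupted Fischer indolization in which hydrazone 9 equilibrates under acid with its ene‑hydrazine tautomer (erasing the α‑stereocentre of 8, so all stereoisomers converge), the chiral phosphate binds the protonated ene‑hydrazine through N–H, carbamate N–H and phenol O–H contacts and selects one face in the irreversible [3,3]‑sigmatropic shift onto the only free ortho carbon (a dynamic kinetic resolution that sets C3a), after which rearomatisation, closure of the aniline N onto the aldimine and loss of NH3 (trapped by the resin so the catalyst turns over) give 3H‑indole 10, whose C=N is attacked by the carbamate N–H from the only face that allows a cis‑fused 5/5 aminal (fixing C8a); the closest known reaction types are the racemic interrupted Fischer indolization of arylhydrazines with N‑acyl hemiaminals in aqueous acetic acid and the SPINOL‑phosphoric‑acid‑catalysed asymmetric Fischer indolization run with a weakly acidic resin as ammonia scavenger.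

**Step 6**
Reactants: 11 tert‑butyl (3aS,8aS)‑7‑bromo‑4‑hydroxy‑5‑iodo‑3a‑(3‑methylbut‑2‑en‑1‑yl)‑3,3a,8,8a‑tetrahydropyrrolo[2,3‑b]indole‑1(2H)‑carboxylate; 12 2‑methylbut‑3‑yn‑2‑ol
Product: 14 N1‑Boc furan‑fused tetracycle (the target with Boc in place of N‑CH3), via alkynylphenol 13 (not isolated)
Conditions: Pd(PPh3)2Cl2 (3 mol%), CuI (6 mol%), Et3N, DMF (degassed), rt → 60 °C
Reagents that add atoms: none
Why: Sonogashira coupling is chemoselective for C–I over C–Br, and the resulting ortho‑alkynylphenol undergoes Cu/Pd‑promoted 5‑endo‑dig hydroalkoxylation to the 2‑substituted benzofuran under the same conditions; no stereocentre is touched.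

**Step 7**
Reactants: 14 N1‑Boc furan‑fused tetracycle
Product: 15 2‑[(3aS,8aS)‑7‑bromo‑1‑methyl‑3a‑(3‑methylbut‑2‑en‑1‑yl)‑hexahydropyrrolo[2,3‑b]indole fused at C4(O)–C5 to a furan]propan‑2‑ol (target)
Conditions: LiAlH4 (6 equiv), THF, 0 → 60 °C; Fieser work‑up
Reagents that add atoms: none
Why: LiAlH4 reduction of the tert‑butyl carbamate converts N–CO2tBu into N–CH3, while the cis‑fused aminal, the trisubstituted alkene, the tertiary alkoxide and (at ≤60 °C) the electron‑rich aryl bromide are left intact, so both stereocentres are retained.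

**Compound list**
1 | 3‑amino‑4‑bromophenol | Nc1cc(O)ccc1Br | starting material
2 | 5‑amino‑4‑bromo‑2‑iodophenol | Nc1cc(O)c(I)cc1Br | intermediate
3 | 2‑bromo‑5‑hydroxy‑4‑iodobenzenediazonium chloride | Oc1cc([N+]#N)c(Br)cc1I.[Cl-] | intermediate (not isolated)
4 | 4‑bromo‑5‑hydrazinyl‑2‑iodophenol | NNc1cc(O)c(I)cc1Br | intermediate
5 | tert‑butyl 2‑oxopyrrolidine‑1‑carboxylate | CC(C)(C)OC(=O)N1CCCC1=O | starting material
6 | 1‑bromo‑3‑methylbut‑2‑ene (prenyl bromide) | CC(C)=CCBr | starting material
7 | tert‑butyl 3‑(3‑methylbut‑2‑en‑1‑yl)‑2‑oxopyrrolidine‑1‑carboxylate, racemic | CC(C)=CCC1CCN(C(=O)OC(C)(C)C)C1=O | intermediate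
8 | tert‑butyl 2‑hydroxy‑3‑(3‑methylbut‑2‑en‑1‑yl)pyrrolidine‑1‑carboxylate, racemic cis/trans mixture | CC(C)=CCC1CCN(C(=O)OC(C)(C)C)C1O | intermediate
9 | (2‑bromo‑5‑hydroxy‑4‑iodophenyl)hydrazone of tert‑butyl (3‑formyl‑6‑methylhept‑5‑en‑1‑yl)carbamate, racemic | CC(C)=CCC(CCNC(=O)OC(C)(C)C)C=NNc1cc(O)c(I)cc1Br | intermediate (not isolated)
10 | tert‑butyl {2‑[(3S)‑7‑bromo‑4‑hydroxy‑5‑iodo‑3‑(3‑methylbut‑2‑en‑1‑yl)‑3H‑indol‑3‑yl]ethyl}carbamate | CC(C)=CC[C@@]1(CCNC(=O)OC(C)(C)C)C=Nc2c(Br)cc(I)c(O)c21 | intermediate (not isolated)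
11 | tert‑butyl (3aS,8aS)‑7‑bromo‑4‑hydroxy‑5‑iodo‑3a‑(3‑methylbut‑2‑en‑1‑yl)‑3,3a,8,8a‑tetrahydropyrrolo[2,3‑b]indole‑1(2H)‑carboxylate (cis‑fused) | CC(C)=CC[C@@]12CCN(C(=O)OC(C)(C)C)[C@@H]1Nc1c(Br)cc(I)c(O)c12 | intermediate
12 | 2‑methylbut‑3‑yn‑2‑ol | CC(C)(O)C#C | starting material
13 | tert‑butyl (3aS,8aS)‑7‑bromo‑4‑hydroxy‑5‑(3‑hydroxy‑3‑methylbut‑1‑yn‑1‑yl)‑3a‑(3‑methylbut‑2‑en‑1‑yl)‑3,3a,8,8a‑tetrahydropyrrolo[2,3‑b]indole‑1(2H)‑carboxylate | CC(C)=CC[C@@]12CCN(C(=O)OC(C)(C)C)[C@@H]1Nc1c(Br)cc(C#CC(C)(C)O)c(O)c12 | intermediate (not isolated)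
14 | N1‑Boc tetracycle: (3aS,8aS)‑7‑bromo‑3a‑prenyl‑hexahydropyrrolo[2,3‑b]indole with N1‑CO2tBu, N8–H, and a furan fused across C4 (O) and C5 (C) carrying 2‑hydroxypropan‑2‑yl on the furan carbon next to O | CC(C)=CC[C@@]12CCN(C(=O)OC(C)(C)C)[C@@H]1Nc1c(Br)cc3cc(C(C)(C)O)oc3c12 | intermediate
15 | target CNP0306513.1: as 14 but N1–CH3; (3aS,8aS), cis‑fused | CC(C)=CC[C@@]12CCN(C)[C@@H]1Nc1c(Br)cc3cc(C(C)(C)O)oc3c12 | target

**Count**
Total steps: 7. Longest linear sequence: 5 (steps 1, 2, 5, 6, 7); steps 3 and 4 form the second branch.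

**Three steps most likely to fail, with fallbacks**

Step 5 (asymmetric interrupted Fischer cascade): the enantioselectivity is unproven, the [3,3] shift must go to a carbon flanked by OH while building a quaternary centre, and the free N–H hydrazone may react slowly or unselectively. Fallback: set out from 4 and 8 and run the cascade without chiral control under the established Brønsted‑acid conditions (AcOH/H2O 1:1, 60 °C) to obtain the racemic cis‑fused carbamate F1; separate the enantiomers by preparative chiral SFC and return to the route at 11. Half of the material is lost.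

Step 2 (hydrazine from the iodo‑aminophenol): the electron‑rich diazonium salt and the free hydrazinophenol are prone to azo coupling and air oxidation. Fallback: set out from 2 and transfer an NH‑Boc group to the aniline nitrogen by electrophilic N‑amination with tert‑butyl 3‑(4‑cyanophenyl)oxaziridine‑2‑carboxylate (CH2Cl2, rt) to give tert‑butyl 2‑(2‑bromo‑5‑hydroxy‑4‑iodophenyl)hydrazine‑1‑carboxylate F2, a bench‑stable protected hydrazine; cleave the Boc group with HCl in dioxane and neutralise under argon to return to the route at 4. This avoids the diazonium salt entirely.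

Step 7 (carbamate to N‑methyl with LiAlH4): hydrodebromination of the aryl bromide, or base‑induced opening of the N8–H aminal followed by over‑reduction, may compete. Fallback: set out from 14, remove the Boc group under buffered Lewis‑acid conditions (TMSOTf, 2,6‑lutidine, CH2Cl2, 0 °C; then K2CO3/MeOH to cleave the silyl carbamate and the transient silyl ether) to give the N1–H secondary amine F3, and methylate it by reductive amination (aqueous formaldehyde 1.0 equiv, NaBH(OAc)3, 0 °C), returning to the route at 15. The hindered ortho‑bromo anilinic N8 is far less nucleophilic than the aliphatic N1, and no aluminium hydride is used.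

**Further compounds**
F1 | step 5 | racemic cis‑fused tert‑butyl 7‑bromo‑4‑hydroxy‑5‑iodo‑3a‑(3‑methylbut‑2‑en‑1‑yl)‑3,3a,8,8a‑tetrahydropyrrolo[2,3‑b]indole‑1(2H)‑carboxylate (racemate of 11) | CC(C)=CCC12CCN(C(=O)OC(C)(C)C)C1Nc1c(Br)cc(I)c(O)c12
F2 | step 2 | tert‑butyl 2‑(2‑bromo‑5‑hydroxy‑4‑iodophenyl)hydrazine‑1‑carboxylate | CC(C)(C)OC(=O)NNc1cc(O)c(I)cc1Br
F3 | step 7 | N1–H secondary amine corresponding to 14 and 15 (same spatial arrangement; 3aS,8aR by CIP) | CC(C)=CC[C@@]12CCN[C@@H]1Nc1c(Br)cc3cc(C(C)(C)O)oc3c12
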